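**Retrosynthetic overview**

1. Tetralin locants are used: C1 is the CH carrying the pendant guaiacyl ring, C2 and C3 are the two CH–CH2OH carbons, C4 is the ring CH2, C4a/C8a are the fusion carbons of ring A (C5–C8), and ring B is the saturated ring. The last disconnections are the two phenols (carried as benzyl ethers) and the two hydroxymethyl groups (carried as a C2 methyl ester and a C3 acyl oxazolidinone, both removed by one hydride reduction).
2. Key disconnection: ring B is cut at C3–C4 and at C8a–C1 in one move, a formal (3+3) annulation. The fragments are 4-(benzyloxy)-3,5-dimethoxybenzyl bromide (ring A plus C4) and the chiral imide of an (E)-arylidene succinic half-ester (C1–C2–C3 plus the pendant ring).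
3. Enabling feature: C3 bears a carbonyl-level arm, so it can be an enolate carbon. C1 is benzylic to the pendant ring and para to its C4' oxygen, and C1=C2 is conjugated to the C2 ester, so C1 is a cationic acceptor. C8a is ortho to the C8 methoxy and para to the C6 methoxy group, and the two ring positions ortho to C4a in the symmetric 3,5-dimethoxy unit are equivalent, so the Friedel–Crafts closure has one regiochemical outcome.
4. The arylidene succinate comes from a Stobbe condensation of O-benzylvanillin with dimethyl succinate. The (S)-4-benzyl oxazolidinone sets C3, and C3 relays to C1 and C2 during ring closure.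
5. Ring order: ring A and the pendant ring are bought; ring B is the only ring made (step 6).

Key step: step 6

Remark on the chemistry: the SMILES is read as the (1R,2S,3S) isomer (tetralin locants), in which the C1 aryl group, the C2 hydroxymethyl group and the C3 hydroxymethyl group are mutually trans.

**Route**

Step 1
Reactants: 1 4-(benzyloxy)-3-methoxybenzaldehyde; 2 dimethyl succinate
Product: 3 (E)-4-[4-(benzyloxy)-3-methoxyphenyl]-3-(methoxycarbonyl)but-3-enoic acid
Conditions: NaOMe, MeOH, reflux; then aq. HCl
Reagents that add atoms: none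
Why: Stobbe condensation: the succinate enolate condenses with the aldehyde, irreversible carboxylate formation drives the reaction to the half-ester, and the E geometry (aryl trans to the conjugated ester) is the one favoured for arylidene succinates.

Step 2
Reactants: 3 (E)-4-[4-(benzyloxy)-3-methoxyphenyl]-3-(methoxycarbonyl)but-3-enoic acid; 4 (S)-4-benzyl-1,3-oxazolidin-2-one
Product: 6 methyl (E)-2-[4-(benzyloxy)-3-methoxybenzylidene]-4-[(S)-4-benzyl-2-oxo-1,3-oxazolidin-3-yl]-4-oxobutanoate, via mixed pivalic anhydride 5 (not isolated)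
Conditions: t-BuCOCl, Et3N, THF, −20 °C; then 4, LiCl, −20 °C to rt
Reagents that add atoms: none
Why: N-acylation of an oxazolidinone auxiliary through a mixed anhydride, in which the hindered pivaloyl carbonyl directs the LiCl/Et3N-activated oxazolidinone to the desired carbonyl; no stereocentre is formed.

Step 3
Reactants: 7 4-hydroxy-3,5-dimethoxybenzaldehyde (syringaldehyde)
Product: 8 4-(benzyloxy)-3,5-dimethoxybenzaldehyde
Conditions: BnBr, K2CO3, DMF, rt
Reagents that add atoms: benzyl bromide, BrCc1ccccc1
Why: Williamson ether synthesis on the phenoxide, the only acidic site of the substrate.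

Step 4
Reactants: 8 4-(benzyloxy)-3,5-dimethoxybenzaldehyde
Product: 9 [4-(benzyloxy)-3,5-dimethoxyphenyl]methanol
Conditions: NaBH4, MeOH, 0 °C
Reagents that add atoms: none
Why: Borohydride reduction of an aryl aldehyde to the benzylic alcohol; the aryl ethers are inert.

Step 5
Reactants: 9 [4-(benzyloxy)-3,5-dimethoxyphenyl]methanol
Product: 10 2-(benzyloxy)-5-(bromomethyl)-1,3-dimethoxybenzene
Conditions: PBr3, CH2Cl2, 0 °C
Reagents that add atoms: phosphorus tribromide, BrP(Br)Br
Why: Conversion of a benzylic alcohol into the bromide with PBr3 (SN2 displacement of the activated hydroxyl by bromide), cold and brief so that the aryl benzyl ether survives.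

Step 6
Reactants: 6 methyl (E)-2-[4-(benzyloxy)-3-methoxybenzylidene]-4-[(S)-4-benzyl-2-oxo-1,3-oxazolidin-3-yl]-4-oxobutanoate; 10 2-(benzyloxy)-5-(bromomethyl)-1,3-dimethoxybenzene
Product: 13 methyl (1R,2S,3S)-7-(benzyloxy)-1-[4-(benzyloxy)-3-methoxyphenyl]-3-{[(S)-4-benzyl-2-oxo-1,3-oxazolidin-3-yl]carbonyl}-6,8-dimethoxy-1,2,3,4-tetrahydronaphthalene-2-carboxylate, via sodium enolate 11 (not isolated), via alkylated imide 12 (not isolated)
Conditions: NaN(SiMe3)2 (1.05 equiv), THF, −78 °C; 10 (0.95 equiv), −78 to −20 °C; then CF3CO2H (large excess), CH2Cl2, −20 °C to rt, one flask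
Reagents that add atoms: none
Why: NaN(SiMe3)2 gives the chelated Z sodium enolate 11, which is benzylated by bromide 10 at C3 on the face away from the 4-benzyl group of the oxazolidinone (Evans alkylation, SN2), forming the C3–C4 bond of 12 and fixing C3 as S. The acid then protonates the arylidene ester of 12 at C2 to give the C1 cation of quinone methide type, stabilised through the para benzyloxy oxygen of the pendant ring, and C8a of ring A attacks C1 in an intramolecular Friedel–Crafts (Michael-type) hydroarylation that closes ring B in the 6-endo-trig mode and forms the C8a–C1 bond. The closest known reaction types are the benzylation of sodium enolates of arylidene succinyl oxazolidinones and the CF3CO2H-mediated cyclisation of arylidene benzyl succinates and butyrolactones to 1-aryltetralins, here run in one flask. C1 and C2 are controlled by C3: protonation at C2 is reversible before ring closure, and closure should pass through the chair-like transition state in which the C3 acyl group, the C2 ester and the C1 aryl group are all equatorial, which gives the 1,2-trans, 2,3-trans isomer (C1 R, C2 S). The step needs alkylation at C3 and not at C1 of the dienolate, secured by the hindered aryl- and ester-conjugated C1, and a single Friedel–Crafts regioisomer, secured by the equivalence of the two ring positions ortho to C4a in the symmetric 3,5-dimethoxy unit and by their ortho/para activation through the methoxy groups, while the pendant ring cannot reach a six-membered closure. Bromide 10 is the limiting component so that no benzylic electrophile remains when the acid is added.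

Step 7
Reactants: 13 methyl (1R,2S,3S)-7-(benzyloxy)-1-[4-(benzyloxy)-3-methoxyphenyl]-3-{[(S)-4-benzyl-2-oxo-1,3-oxazolidin-3-yl]carbonyl}-6,8-dimethoxy-1,2,3,4-tetrahydronaphthalene-2-carboxylate
Product: 14 [(1R,2S,3S)-7-(benzyloxy)-1-[4-(benzyloxy)-3-methoxyphenyl]-6,8-dimethoxy-1,2,3,4-tetrahydronaphthalene-2,3-diyl]dimethanol
Conditions: LiAlH4, THF, 0 °C to rt; aq. potassium sodium tartrate
Reagents that add atoms: none
Why: Hydride reduction of the methyl ester and of the exocyclic imide carbonyl to primary alcohols (reductive removal of the oxazolidinone auxiliary); hydride adds only at the carbonyl carbons and the cold conditions should leave C1, C2 and C3 untouched.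

Step 8
Reactants: 14 [(1R,2S,3S)-7-(benzyloxy)-1-[4-(benzyloxy)-3-methoxyphenyl]-6,8-dimethoxy-1,2,3,4-tetrahydronaphthalene-2,3-diyl]dimethanol
Product: 15 (1R,2S,3S)-1-(4-hydroxy-3-methoxyphenyl)-2,3-bis(hydroxymethyl)-6,8-dimethoxy-1,2,3,4-tetrahydronaphthalen-7-ol
Conditions: H2 (1 atm), Pd/C, EtOAc/MeOH, rt
Reagents that add atoms: none
Why: Catalytic hydrogenolysis of the two aryl benzyl ethers; the benzylic C–C bonds of the tetralin and the primary alcohols are inert and no stereocentre is involved.

**Compound list**

1 | 4-(benzyloxy)-3-methoxybenzaldehyde | COc1cc(C=O)ccc1OCc1ccccc1 | starting material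
2 | dimethyl succinate | COC(=O)CCC(=O)OC | starting material
3 | (E)-4-[4-(benzyloxy)-3-methoxyphenyl]-3-(methoxycarbonyl)but-3-enoic acid | COC(=O)/C(=C/c1ccc(OCc2ccccc2)c(OC)c1)CC(=O)O | intermediate
4 | (S)-4-benzyl-1,3-oxazolidin-2-one | O=C1N[C@@H](Cc2ccccc2)CO1 | starting material
5 | mixed anhydride of acid 3 with pivalic acid | COC(=O)/C(=C/c1ccc(OCc2ccccc2)c(OC)c1)CC(=O)OC(=O)C(C)(C)C | intermediate
6 | methyl (E)-2-[4-(benzyloxy)-3-methoxybenzylidene]-4-[(S)-4-benzyl-2-oxo-1,3-oxazolidin-3-yl]-4-oxobutanoate | COC(=O)/C(=C/c1ccc(OCc2ccccc2)c(OC)c1)CC(=O)N1[C@@H](Cc2ccccc2)COC1=O | intermediate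
7 | 4-hydroxy-3,5-dimethoxybenzaldehyde (syringaldehyde) | COc1cc(C=O)cc(OC)c1O | starting material
8 | 4-(benzyloxy)-3,5-dimethoxybenzaldehyde | COc1cc(C=O)cc(OC)c1OCc1ccccc1 | intermediate
9 | [4-(benzyloxy)-3,5-dimethoxyphenyl]methanol | COc1cc(CO)cc(OC)c1OCc1ccccc1 | intermediate
10 | 2-(benzyloxy)-5-(bromomethyl)-1,3-dimethoxybenzene | COc1cc(CBr)cc(OC)c1OCc1ccccc1 | intermediate
11 | sodium (Z)-enolate of imide 6 | COC(=O)/C(=C/c1ccc(OCc2ccccc2)c(OC)c1)/C=C(\[O-])N1[C@@H](Cc2ccccc2)COC1=O.[Na+] | intermediate
12 | methyl (3S)-2-[(E)-4-(benzyloxy)-3-methoxybenzylidene]-3-[4-(benzyloxy)-3,5-dimethoxybenzyl]-4-[(S)-4-benzyl-2-oxo-1,3-oxazolidin-3-yl]-4-oxobutanoate | COC(=O)/C(=C/c1ccc(OCc2ccccc2)c(OC)c1)[C@H](Cc1cc(OC)c(OCc2ccccc2)c(OC)c1)C(=O)N1[C@@H](Cc2ccccc2)COC1=O | intermediate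
13 | methyl (1R,2S,3S)-7-(benzyloxy)-1-[4-(benzyloxy)-3-methoxyphenyl]-3-{[(S)-4-benzyl-2-oxo-1,3-oxazolidin-3-yl]carbonyl}-6,8-dimethoxy-1,2,3,4-tetrahydronaphthalene-2-carboxylate | COc1cc([C@@H]2c3c(cc(OC)c(OCc4ccccc4)c3OC)C[C@H](C(=O)N3[C@@H](Cc4ccccc4)COC3=O)[C@H]2C(=O)OC)ccc1OCc1ccccc1 | intermediate
14 | [(1R,2S,3S)-7-(benzyloxy)-1-[4-(benzyloxy)-3-methoxyphenyl]-6,8-dimethoxy-1,2,3,4-tetrahydronaphthalene-2,3-diyl]dimethanol | COc1cc([C@@H]2c3c(cc(OC)c(OCc4ccccc4)c3OC)C[C@H](CO)[C@H]2CO)ccc1OCc1ccccc1 | intermediate
15 | (1R,2S,3S)-1-(4-hydroxy-3-methoxyphenyl)-2,3-bis(hydroxymethyl)-6,8-dimethoxy-1,2,3,4-tetrahydronaphthalen-7-ol | COc1cc([C@@H]2c3c(cc(OC)c(O)c3OC)C[C@H](CO)[C@H]2CO)ccc1O | target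

**Step count and risks**

Total step count: 8.
Longest linear sequence: 6 steps (steps 3, 4, 5, 6, 7, 8).

Steps most likely to fail:

1. Step 6. The acid stage may stall because THF and the silylamine by-product buffer the acid. Benzyl ethers may be lost on long exposure to the acid. Ring closure may also pass through a transition state that places the C2 ester cis to the C1 aryl group. The fallback separates the two bond formations and puts C2 under thermodynamic control. It sets out from 6 and 10: the alkylation is run as above, quenched with aq. NH4Cl, and the alkylated imide 12 is isolated. 12 is then cyclised in a separate flask with catalytic CF3SO3H in CH2Cl2 at 0 °C to the cyclised imide 13. Treatment of 13 with NaOMe in MeOH exchanges the auxiliary for methoxide and should let the epimerisable centres C2 and C3 settle trans to each other and to the fixed C1 aryl group, giving dimethyl (1R,2S,3S)-7-(benzyloxy)-1-[4-(benzyloxy)-3-methoxyphenyl]-6,8-dimethoxy-1,2,3,4-tetrahydronaphthalene-2,3-dicarboxylate F1. LiAlH4 reduction of F1 in THF at 0 °C gives the diol, and the route is rejoined at 14.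

2. Step 7. Hydride may attack the ring carbonyl of the auxiliary (ring opening instead of release), reduction of the hindered C2 ester may be incomplete, or C2/C3 may epimerise at the aldehyde stage. The fallback removes the auxiliary by hydrolysis before any reduction. It sets out from 13: LiOH/H2O2 in THF/H2O at 0 °C cleaves the exocyclic imide bond and gives (1R,2S,3S)-7-(benzyloxy)-1-[4-(benzyloxy)-3-methoxyphenyl]-6,8-dimethoxy-2-(methoxycarbonyl)-1,2,3,4-tetrahydronaphthalene-3-carboxylic acid F2 (tetralin locants as in the route), with recovery of 4. LiAlH4 in THF then reduces the acid and the ester of F2 together, and the route is rejoined at 14.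

3. Step 1. The condensation may be incomplete, E/Z control may be lost, or hot methoxide may over-hydrolyse to the diacid. The fallback replaces the Stobbe condensation by a Horner–Wadsworth–Emmons olefination. It sets out from 1: trimethyl phosphonoacetate is alkylated with tert-butyl bromoacetate (NaH, THF) to 4-tert-butyl 1-methyl 2-(dimethoxyphosphoryl)butanedioate F3. The sodium salt of F3 (NaH, THF, 0 °C to rt) condenses with 1 to 4-tert-butyl 1-methyl (E)-2-[4-(benzyloxy)-3-methoxybenzylidene]butanedioate F4. Cleavage of the tert-butyl ester of F4 with CF3CO2H in CH2Cl2 at 0 °C gives the half-ester, and the route is rejoined at 3.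

**Further compounds**

F1 | step 6 | dimethyl (1R,2S,3S)-7-(benzyloxy)-1-[4-(benzyloxy)-3-methoxyphenyl]-6,8-dimethoxy-1,2,3,4-tetrahydronaphthalene-2,3-dicarboxylate | COc1cc([C@@H]2c3c(cc(OC)c(OCc4ccccc4)c3OC)C[C@H](C(=O)OC)[C@H]2C(=O)OC)ccc1OCc1ccccc1
F2 | step 7 | (1R,2S,3S)-7-(benzyloxy)-1-[4-(benzyloxy)-3-methoxyphenyl]-6,8-dimethoxy-2-(methoxycarbonyl)-1,2,3,4-tetrahydronaphthalene-3-carboxylic acid | COc1cc([C@@H]2c3c(cc(OC)c(OCc4ccccc4)c3OC)C[C@H](C(=O)O)[C@H]2C(=O)OC)ccc1OCc1ccccc1
F3 | step 1 | 4-tert-butyl 1-methyl 2-(dimethoxyphosphoryl)butanedioate | COC(=O)C(CC(=O)OC(C)(C)C)P(=O)(OC)OC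
F4 | step 1 | 4-tert-butyl 1-methyl (E)-2-[4-(benzyloxy)-3-methoxybenzylidene]butanedioate | COC(=O)/C(=C/c1ccc(OCc2ccccc2)c(OC)c1)CC(=O)OC(C)(C)C
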